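**Retrosynthetic overview**

1. The target is a (2S)-flavanone (rings A and C plus phenyl) that carries on C6 a trans-(1'S,6'S)-3'-methyl-6'-isopropylcyclohex-2'-enyl group. Ring C is opened last: C4–C4a by Parham cyclisation of an aryl bromide onto a Weinreb amide, and O1–C2 by Mitsunobu inversion of an (R)-β-hydroxy Weinreb amide at the one unhindered phenol.
2. The aryl–C1' bond and the cyclohexene are disconnected together. C2' is an unsubstituted CH between the methyl-bearing C3' and the aryl-bearing C1'; taken out as a CBr2 unit it leaves a cyclopentene. Silver-induced cyclopropyl-to-allyl opening of the gem-dibromobicyclo[3.1.0]hexane puts it back while phloroglucinol is bound at C1', trans to the isopropyl group on C6'.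
3. Enabling feature: the allyl triad C1'(H)(aryl)–C2'(H)=C3'(Me) next to the C6' stereocentre. The cation terminus made by the ring expansion is the carbon that must carry ring A. Threefold-symmetric phloroglucinol leaves no 6- versus 8-question at this stage; it is settled afterwards by which oxygen is alkylated.
4. The (S)-cyclopentene comes from (R)-p-menth-1-ene by excision of one ring carbon (ozonolysis, aldol condensation, decarbonylation). The bromine left on C2' by the ring expansion is removed in the Parham step.
5. Ring order: cyclopentene, then cyclohexene (ring expansion, step 5), then ring C (step 10); both benzene rings are bought.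

Key step: step 5

Remark (assumption): the two free aromatic CH positions of the bis-MOM ether made in step 8 are treated as one position, because rotation about the aryl–cyclohexenyl bond exchanges them; (R)-(+)-p-menth-1-ene, anhydrous phloroglucinol and ethyl (3R)-3-hydroxy-3-phenylpropanoate are taken as purchased.

**Route**

Step 1
Reactants: 1 (4R)-1-methyl-4-(propan-2-yl)cyclohex-1-ene [(R)-(+)-p-menth-1-ene]
Product: 3 (3R)-6-oxo-3-(propan-2-yl)heptanal, via secondary ozonide 2 (not isolated)
Conditions: O3, CH2Cl2, −78 °C; then PPh3, −78 °C → rt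
Reagents that add atoms: ozone, [O-][O+]=O
Why: Ozonolysis of the only C=C bond ([3+2] cycloaddition, cycloreversion and recombination to ozonide 2, then reduction by the phosphine) cuts the ring between C1 and C2 and leaves the isopropyl stereocentre, which is β to the new aldehyde, untouched.

Step 2
Reactants: 3 (3R)-6-oxo-3-(propan-2-yl)heptanal
Product: 4 (5S)-2-methyl-5-(propan-2-yl)cyclopent-1-ene-1-carbaldehyde
Conditions: piperidine (cat.), AcOH (cat.), toluene, reflux, Dean–Stark
Reagents that add atoms: none
Why: Amine-catalysed intramolecular aldol condensation in which the enamine of the aldehyde attacks the methyl ketone (five-membered ring, 5-(enolexo)-exo-trig) and water is lost to the tetrasubstituted enal, the stereocentre lying outside every enolisable position.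

Step 3
Reactants: 4 (5S)-2-methyl-5-(propan-2-yl)cyclopent-1-ene-1-carbaldehyde
Product: 5 (3S)-1-methyl-3-(propan-2-yl)cyclopent-1-ene
Conditions: RhCl3·3H2O (cat.), 1,3-bis(diphenylphosphino)propane (cat.), diglyme, reflux; product distilled out as it forms
Reagents that add atoms: none
Why: Rhodium-catalysed decarbonylation of the aldehyde (Tsuji–Wilkinson type: C–H oxidative addition, CO extrusion, C–H reductive elimination) replaces CHO by H with retention of the alkene position, and continuous distillation should remove the volatile alkene before it can isomerise.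

Step 4
Reactants: 5 (3S)-1-methyl-3-(propan-2-yl)cyclopent-1-ene
Product: 6 (1R,4S,5S)-6,6-dibromo-1-methyl-4-(propan-2-yl)bicyclo[3.1.0]hexane
Conditions: CHBr3, KOt-Bu, pentane, −20 → 0 °C; used cold, not distilled
Reagents that add atoms: bromoform, BrC(Br)Br
Why: Cheletropic addition of dibromocarbene (α-elimination of bromoform) to the electron-rich trisubstituted alkene gives the cis-fused cyclopropane, mainly anti to the isopropyl group, and the minor syn adduct would lead to the same cation in step 5.

Step 5
Reactants: 6 (1R,4S,5S)-6,6-dibromo-1-methyl-4-(propan-2-yl)bicyclo[3.1.0]hexane; 7 phloroglucinol (benzene-1,3,5-triol)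
Product: 9 2-[(1R,6S)-2-bromo-3-methyl-6-(propan-2-yl)cyclohex-2-en-1-yl]benzene-1,3,5-triol, via 2-bromocyclohexenyl cation 8 (not isolated)
Conditions: AgO2CCF3 (1.2 equiv), 7 (3 equiv), (CF3)2CHOH, 0 °C → rt, dark
Reagents that add atoms: none
Why: Proposed new method: silver-assisted departure of the endo bromide of 6 is concerted with disrotatory cyclopropyl-to-allyl opening of the shared C1–C5 bond of the bicycle, so the CBr carbon is inserted into the five-membered ring and 2-bromocyclohexenyl cation 8 results, which alkylates phloroglucinol (Friedel–Crafts) and rearomatises by proton loss. The closest known reaction types are the silver-promoted electrocyclic ring expansion of gem-dibromobicyclo[n.1.0]alkanes with capture by oxygen, nitrogen or tethered carbon nucleophiles and the acid-mediated Friedel–Crafts coupling of phloroglucinols with p-menth-2-enyl cations; what is new is intermolecular capture of the halocyclopropane-derived cation by a free polyphenol. No ring is closed by bond formation: the six-membered ring arises from the five-membered ring by this 2π-electrocyclic opening, in which the ring carbons must turn inward, so the endo bromide leaves and the exo bromide stays on the central allyl carbon. The new stereocentre C1' is controlled by the neighbouring isopropyl-bearing carbon, the arene adding to the allyl terminus on the face anti to isopropyl (trans product). Attack is needed at the secondary terminus next to CH(i-Pr) and not at the methyl-bearing terminus, which the strain of a quaternary carbon carrying a 2,6-dihydroxyaryl group and the reversibility of that addition should secure, as in the bromine-free menthenyl series. The threefold symmetry and the excess of 7 make the site of arylation unambiguous and suppress double alkylation, and the vinylic bromine shields the new alkene from acid-induced cyclisation onto the ortho hydroxyls.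

Step 6
Reactants: 10 ethyl (3R)-3-hydroxy-3-phenylpropanoate
Product: 11 (3R)-3-hydroxy-N-methoxy-N-methyl-3-phenylpropanamide
Conditions: MeNH(OMe)·HCl, i-PrMgCl (excess), THF, −20 → 0 °C
Reagents that add atoms: N,O-dimethylhydroxylamine hydrochloride, CNOC.Cl
Why: Aminolysis of the ester by the chloromagnesium amide of N,O-dimethylhydroxylamine (Weinreb amide formation), the carbinol carbon being untouched as its magnesium alkoxide.

Step 7
Reactants: 9 2-[(1R,6S)-2-bromo-3-methyl-6-(propan-2-yl)cyclohex-2-en-1-yl]benzene-1,3,5-triol; 11 (3R)-3-hydroxy-N-methoxy-N-methyl-3-phenylpropanamide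
Product: 12 (3S)-3-{4-[(1R,6S)-2-bromo-3-methyl-6-(propan-2-yl)cyclohex-2-en-1-yl]-3,5-dihydroxyphenoxy}-N-methoxy-N-methyl-3-phenylpropanamide
Conditions: PPh3, DIAD (added last, dropwise), THF, 0 °C → rt
Reagents that add atoms: none
Why: Mitsunobu etherification (SN2 at the oxyphosphonium-activated benzylic carbinol, inversion from R to S, which sets C2 of the flavanone) should take place only at the phenol para to the cyclohexenyl group, since the other two are screened by the 2-bromocyclohexenyl substituent, and this choice of oxygen fixes the 6- and not the 8-substituted flavanone.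

Step 8
Reactants: 12 (3S)-3-{4-[(1R,6S)-2-bromo-3-methyl-6-(propan-2-yl)cyclohex-2-en-1-yl]-3,5-dihydroxyphenoxy}-N-methoxy-N-methyl-3-phenylpropanamide
Product: 13 (3S)-3-{4-[(1R,6S)-2-bromo-3-methyl-6-(propan-2-yl)cyclohex-2-en-1-yl]-3,5-bis(methoxymethoxy)phenoxy}-N-methoxy-N-methyl-3-phenylpropanamide
Conditions: MOMCl (excess), i-Pr2NEt, CH2Cl2, 0 → 40 °C
Reagents that add atoms: chloromethyl methyl ether, COCCl
Why: Williamson-type O-alkylation of the two remaining phenols to methoxymethyl ethers under amine base, mild enough to leave the β-aryloxy amide intact.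

Step 9
Reactants: 13 (3S)-3-{4-[(1R,6S)-2-bromo-3-methyl-6-(propan-2-yl)cyclohex-2-en-1-yl]-3,5-bis(methoxymethoxy)phenoxy}-N-methoxy-N-methyl-3-phenylpropanamide
Product: 14 (3S)-3-{2-bromo-4-[(1R,6S)-2-bromo-3-methyl-6-(propan-2-yl)cyclohex-2-en-1-yl]-3,5-bis(methoxymethoxy)phenoxy}-N-methoxy-N-methyl-3-phenylpropanamide
Conditions: NBS (1.0 equiv), MeCN, −20 °C, dark
Reagents that add atoms: N-bromosuccinimide, O=C1CCC(=O)N1Br
Why: Electrophilic aromatic bromination of the trioxygenated ring at one of its two free positions, which are constitutionally the same and both ortho to the ether oxygen, while the bromine-deactivated alkene should not compete.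

Step 10
Reactants: 14 (3S)-3-{2-bromo-4-[(1R,6S)-2-bromo-3-methyl-6-(propan-2-yl)cyclohex-2-en-1-yl]-3,5-bis(methoxymethoxy)phenoxy}-N-methoxy-N-methyl-3-phenylpropanamide
Product: 17 (2S)-5,7-bis(methoxymethoxy)-6-[(1S,6S)-3-methyl-6-(propan-2-yl)cyclohex-2-en-1-yl]-2-phenyl-2,3-dihydro-4H-chromen-4-one, via dilithio species 15 (not isolated), via cyclised lithium hemiaminal 16 (not isolated)
Conditions: t-BuLi (4.4 equiv), THF, −78 °C; then AcOH, −78 °C → rt
Reagents that add atoms: none
Why: Parham cyclisation, in which bromine–lithium exchange occurs at both C–Br bonds, the aryllithium closes ring C by 6-exo-trig addition to the Weinreb amide to give the stable chelate 16 that releases the ketone only on work-up, and the alkenyllithium, left without an electrophile, is protonated so that the bromine from the ring expansion is erased in the same operation, C2 not being involved.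

Step 11
Reactants: 17 (2S)-5,7-bis(methoxymethoxy)-6-[(1S,6S)-3-methyl-6-(propan-2-yl)cyclohex-2-en-1-yl]-2-phenyl-2,3-dihydro-4H-chromen-4-one
Product: 18 (2S)-5,7-dihydroxy-6-[(1S,6S)-3-methyl-6-(propan-2-yl)cyclohex-2-en-1-yl]-2-phenyl-2,3-dihydro-4H-chromen-4-one
Conditions: 3 M aq. HCl, MeOH/THF, rt
Reagents that add atoms: none
Why: Acid-catalysed cleavage of both methoxymethyl acetals (transacetalisation to dimethoxymethane) under conditions that related prenylated flavanones withstand, so the C2 stereocentre and the trisubstituted alkene should survive.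

**Compound list**

1 | (4R)-1-methyl-4-(propan-2-yl)cyclohex-1-ene, (R)-(+)-p-menth-1-ene | CC1=CC[C@@H](CC1)C(C)C | starting material
2 | secondary ozonide of 1: 1-methyl-4-(propan-2-yl)-7,8,9-trioxabicyclo[4.2.1]nonane (isopropyl stereocentre as in 1, acetal carbons undefined) | CC12OC(C[C@@H](CC1)C(C)C)OO2 | intermediate
3 | (3R)-6-oxo-3-(propan-2-yl)heptanal | O=CC[C@H](C(C)C)CCC(C)=O | intermediate
4 | (5S)-2-methyl-5-(propan-2-yl)cyclopent-1-ene-1-carbaldehyde | CC1=C(C=O)[C@H](C(C)C)CC1 | intermediate
5 | (3S)-1-methyl-3-(propan-2-yl)cyclopent-1-ene | CC1=C[C@H](C(C)C)CC1 | intermediate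
6 | (1R,4S,5S)-6,6-dibromo-1-methyl-4-(propan-2-yl)bicyclo[3.1.0]hexane (cyclopropane anti to isopropyl) | C[C@@]12CC[C@@H](C(C)C)[C@@H]1C2(Br)Br | intermediate
7 | phloroglucinol, benzene-1,3,5-triol | Oc1cc(O)cc(O)c1 | starting material
8 | 2-bromo-3-methyl-6-(propan-2-yl)cyclohex-2-en-1-yl cation (allyl cation, charge shared by C1 and C3; isopropyl stereocentre as in 6) | CC1=C(Br)[CH+][C@H](C(C)C)CC1 | intermediate
9 | 2-[(1R,6S)-2-bromo-3-methyl-6-(propan-2-yl)cyclohex-2-en-1-yl]benzene-1,3,5-triol | CC1=C(Br)[C@@H](c2c(O)cc(O)cc2O)[C@H](C(C)C)CC1 | intermediate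
10 | ethyl (3R)-3-hydroxy-3-phenylpropanoate | CCOC(=O)C[C@@H](O)c1ccccc1 | starting material
11 | (3R)-3-hydroxy-N-methoxy-N-methyl-3-phenylpropanamide | CON(C)C(=O)C[C@@H](O)c1ccccc1 | intermediate
12 | (3S)-3-{4-[(1R,6S)-2-bromo-3-methyl-6-(propan-2-yl)cyclohex-2-en-1-yl]-3,5-dihydroxyphenoxy}-N-methoxy-N-methyl-3-phenylpropanamide | CC1=C(Br)[C@@H](c2c(O)cc(O[C@@H](CC(=O)N(C)OC)c3ccccc3)cc2O)[C@H](C(C)C)CC1 | intermediate
13 | (3S)-3-{4-[(1R,6S)-2-bromo-3-methyl-6-(propan-2-yl)cyclohex-2-en-1-yl]-3,5-bis(methoxymethoxy)phenoxy}-N-methoxy-N-methyl-3-phenylpropanamide | CC1=C(Br)[C@@H](c2c(OCOC)cc(O[C@@H](CC(=O)N(C)OC)c3ccccc3)cc2OCOC)[C@H](C(C)C)CC1 | intermediate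
14 | (3S)-3-{2-bromo-4-[(1R,6S)-2-bromo-3-methyl-6-(propan-2-yl)cyclohex-2-en-1-yl]-3,5-bis(methoxymethoxy)phenoxy}-N-methoxy-N-methyl-3-phenylpropanamide | CC1=C(Br)[C@@H](c2c(OCOC)c(Br)c(O[C@@H](CC(=O)N(C)OC)c3ccccc3)cc2OCOC)[C@H](C(C)C)CC1 | intermediate
15 | dilithio derivative of 14, both bromine atoms replaced by lithium (stereocentres as in 14) | CC1=C([Li])[C@@H](c2c(OCOC)c([Li])c(O[C@@H](CC(=O)N(C)OC)c3ccccc3)cc2OCOC)[C@H](C(C)C)CC1 | intermediate
16 | cyclised tetrahedral adduct: lithium alkoxide of the N-methoxy-N-methyl hemiaminal at C4 of 17, still lithiated at C2' of the cyclohexene (stereocentres as in 17, C4 undefined) | CC1=C([Li])[C@@H](c2c(OCOC)cc3c(c2OCOC)C(O[Li])(N(C)OC)C[C@@H](c2ccccc2)O3)[C@H](C(C)C)CC1 | intermediate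
17 | (2S)-5,7-bis(methoxymethoxy)-6-[(1S,6S)-3-methyl-6-(propan-2-yl)cyclohex-2-en-1-yl]-2-phenyl-2,3-dihydro-4H-chromen-4-one | CC1=C[C@@H](c2c(OCOC)cc3c(c2OCOC)C(=O)C[C@@H](c2ccccc2)O3)[C@H](C(C)C)CC1 | intermediate
18 | (2S)-5,7-dihydroxy-6-[(1S,6S)-3-methyl-6-(propan-2-yl)cyclohex-2-en-1-yl]-2-phenyl-2,3-dihydro-4H-chromen-4-one | CC1=C[C@@H](c2c(O)cc3c(c2O)C(=O)C[C@@H](c2ccccc2)O3)[C@H](C(C)C)CC1 | target

**Step count and risks**

Total step count: 11. Longest linear sequence: 10 steps (steps 1–5 and 7–11; step 6 is a one-step side branch).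

Step 5 (Proposed new method). The cation may be diverted before the C–C bond forms, by proton loss to a bromodiene or by capture through trifluoroacetate or the solvent, and the electron-rich triol may be oxidised by the silver salt. The fallback sets out from 6 and separates the two events with known chemistry. Gentle heating of 6 (toluene, 80–100 °C) should bring about the thermal electrocyclic ring opening with return of bromide that is typical of gem-dibromobicyclo[n.1.0]alkanes, giving the allylic dibromide (3S,4S)-2,3-dibromo-1-methyl-4-(propan-2-yl)cyclohex-1-ene F1 (its C3 epimer ionises to the same cation). F1 then alkylates an excess of 7 in a silver-free Friedel–Crafts allylation (Zn(OTf)2 cat., CH2Cl2/(CF3)2CHOH, rt), trans to the isopropyl group. The fallback comes back to the route at 9.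

Step 7. The etherification may lose site selectivity (reaction at a hindered phenol or at two phenols), or the activated β-hydroxy amide may eliminate to the cinnamamide faster than it is substituted. The fallback sets out from 9 and replaces kinetic selection in the bond-forming step by a protecting-group sequence. TIPSCl/imidazole (DMF, 0 °C) silylates the unhindered phenol to give 2-[(1R,6S)-2-bromo-3-methyl-6-(propan-2-yl)cyclohex-2-en-1-yl]-5-{[tri(propan-2-yl)silyl]oxy}benzene-1,3-diol F2. MOMCl/i-Pr2NEt converts it into {4-[(1R,6S)-2-bromo-3-methyl-6-(propan-2-yl)cyclohex-2-en-1-yl]-3,5-bis(methoxymethoxy)phenoxy}tri(propan-2-yl)silane F3. TBAF (THF, 0 °C) frees the single phenol 4-[(1R,6S)-2-bromo-3-methyl-6-(propan-2-yl)cyclohex-2-en-1-yl]-3,5-bis(methoxymethoxy)phenol F4. Mitsunobu reaction of F4 with an excess of 11 (PPh3, DIAD), now free of any selectivity constraint, comes back to the route at 13.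

Step 10. Excess t-BuLi or the alkenyllithium may attack the Weinreb amide or deprotonate next to the ether oxygen before ring closure, or exchange at the hindered alkenyl bromide may stay incomplete. The fallback sets out from 14 and does the two jobs separately. n-BuLi (1.05 equiv, THF, −100 °C) should exchange only the aryl bromide, and Parham cyclisation then gives (2S)-6-[(1R,6S)-2-bromo-3-methyl-6-(propan-2-yl)cyclohex-2-en-1-yl]-5,7-bis(methoxymethoxy)-2-phenyl-2,3-dihydro-4H-chromen-4-one F5. Radical hydrodebromination of the alkenyl bromide (Bu3SnH, AIBN, toluene, 80 °C) then comes back to the route at 17.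

**Further compounds**

F1 | step 5 | (3S,4S)-2,3-dibromo-1-methyl-4-(propan-2-yl)cyclohex-1-ene | CC1=C(Br)[C@@H](Br)[C@H](C(C)C)CC1
F2 | step 7 | 2-[(1R,6S)-2-bromo-3-methyl-6-(propan-2-yl)cyclohex-2-en-1-yl]-5-{[tri(propan-2-yl)silyl]oxy}benzene-1,3-diol | CC1=C(Br)[C@@H](c2c(O)cc(O[Si](C(C)C)(C(C)C)C(C)C)cc2O)[C@H](C(C)C)CC1
F3 | step 7 | {4-[(1R,6S)-2-bromo-3-methyl-6-(propan-2-yl)cyclohex-2-en-1-yl]-3,5-bis(methoxymethoxy)phenoxy}tri(propan-2-yl)silane | CC1=C(Br)[C@@H](c2c(OCOC)cc(O[Si](C(C)C)(C(C)C)C(C)C)cc2OCOC)[C@H](C(C)C)CC1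
F4 | step 7 | 4-[(1R,6S)-2-bromo-3-methyl-6-(propan-2-yl)cyclohex-2-en-1-yl]-3,5-bis(methoxymethoxy)phenol | CC1=C(Br)[C@@H](c2c(OCOC)cc(O)cc2OCOC)[C@H](C(C)C)CC1
F5 | step 10 | (2S)-6-[(1R,6S)-2-bromo-3-methyl-6-(propan-2-yl)cyclohex-2-en-1-yl]-5,7-bis(methoxymethoxy)-2-phenyl-2,3-dihydro-4H-chromen-4-one | CC1=C(Br)[C@@H](c2c(OCOC)cc3c(c2OCOC)C(=O)C[C@@H](c2ccccc2)O3)[C@H](C(C)C)CC1
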